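**Plan**

- Retrosynthetic cuts, in order: (i) the C4–C4a bond of the chroman, by reversing a 1,2-shift of C4 back onto C8a, which leads to a 1-oxaspiro[4.5]deca-6,9-dien-8-one (an oxolane spiro-fused to a cyclohexadienone); (ii) the O1–C8a bond (dearomatising spiro-etherification of a para-alkylphenol); (iii) the aryl–C4 bond (Heck); (iv) the C1–O bond of phytol, transposed through a 2,3-epoxy alcohol.
- Enabling feature: O1 and the C6 hydroxyl are para on the benzene ring (a hydroquinone mono-ether). C8a can therefore be carried as the quaternary O,C-disubstituted carbon of a cyclohexa-2,5-dienone whose carbonyl is the later C6–OH, and C4 only has to move from C8a to the neighbouring C4a.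
- Forward order: chain first (phytol to (R)-isophytol), then the arene is joined, then the five-membered oxolane ring is made by oxidative spirocyclisation, and last the six-membered pyran ring by ring enlargement with re-aromatisation, which frees the phenol directly. No protecting group is used.
- Stereochemistry: 4'R and 8'R come from natural phytol. C2 comes from a Sharpless epoxidation and is carried through as a C–O bond that is never broken. The spiro centre is transient.

Key step: step 7

Assumption: natural phytol is taken as the commercial (2E,7R,11R) isomer, and D-(−)-diethyl tartrate is taken as the tartrate enantiomer that gives the (2R,3R)-epoxide of an (E)-3-methylalk-2-en-1-ol (the mirror image of the L-(+)-tartrate/(2S,3S) outcome known for geraniol).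

**Route**

Step 1
Reactants: 1 natural phytol, (2E,7R,11R)-3,7,11,15-tetramethylhexadec-2-en-1-ol
Product: 2 (2R,3R)-2,3-epoxyphytol, [(2R,3R)-3-methyl-3-[(4R,8R)-4,8,12-trimethyltridecyl]oxiran-2-yl]methanol
Conditions: Ti(OiPr)4 (10 mol%), D-(−)-diethyl tartrate (12 mol%), t-BuOOH (2 equiv, in decane), 4 Å MS, CH2Cl2, −20 °C
Reagents that add atoms: tert-butyl hydroperoxide, CC(C)(C)OO
Why: Sharpless asymmetric epoxidation of a trisubstituted E-allylic alcohol; the titanium–D-tartrate complex delivers the peroxide oxygen to one face of C2=C3 and so sets the tertiary C–O centre (C3, R) and C2 (R) under reagent control, independent of the remote 7R,11R centres.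

Step 2
Reactants: 2 (2R,3R)-2,3-epoxyphytol
Product: 3 (2S,3R)-2-(iodomethyl)-3-methyl-3-[(4R,8R)-4,8,12-trimethyltridecyl]oxirane
Conditions: PPh3, I2, imidazole, CH2Cl2, 0 °C, dark
Reagents that add atoms: iodine, II
Why: Appel-type (Garegg–Samuelsson) iodination of the primary alcohol through the alkoxyphosphonium ion; SN2 at CH2 leaves both epoxide carbons untouched (the 2S descriptor is a change of CIP priority only).

Step 3
Reactants: 3 epoxy iodide
Product: 4 (R)-isophytol, (3R,7R,11R)-3,7,11,15-tetramethylhexadec-1-en-3-ol
Conditions: Zn dust, AcOH (cat.), EtOH, 25–60 °C; aq. NH4Cl work-up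
Reagents that add atoms: none
Why: zinc inserts into the C–I bond and the β-oxygen of the epoxide is expelled (reductive ring opening of a 2,3-epoxy iodide), which transposes the function to the tertiary vinyl carbinol with the C3–O bond, and so the R configuration, intact.

Step 4
Reactants: 4 (R)-isophytol; 5 4-bromo-3-methylphenol
Product: 6 4-[(1E,3R,7R,11R)-3-hydroxy-3,7,11,15-tetramethylhexadec-1-en-1-yl]-3-methylphenol
Conditions: Pd(OAc)2 (3 mol%), P(o-tol)3 (8 mol%), Et3N, DMF, 95 °C
Reagents that add atoms: none
Why: Mizoroki–Heck arylation of a monosubstituted alkene; syn-insertion places the aryl group on the terminal carbon, and β-hydride elimination can only go towards the benzylic hydrogen because C3 is quaternary, so the E-styrene should form without touching the carbinol centre.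

Step 5
Reactants: 6 styrenyl carbinol
Product: 7 4-[(3R,7R,11R)-3-hydroxy-3,7,11,15-tetramethylhexadecyl]-3-methylphenol
Conditions: H2 (1 atm), 5% Pd/C, EtOAc, 20 °C
Reagents that add atoms: none
Why: heterogeneous hydrogenation of the conjugated 1,2-disubstituted alkene is fast at 1 atm in a neutral solvent, conditions under which the phenol and the tertiary alcohol should be retained.

Step 6
Reactants: 7 para-(3-hydroxyalkyl)phenol
Product: 8 (2R)-2,6-dimethyl-2-[(4R,8R)-4,8,12-trimethyltridecyl]-1-oxaspiro[4.5]deca-6,9-dien-8-one (both epimers at the spiro carbon C5)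
Conditions: PhI(OAc)2 (1.1 equiv), MeCN, 0 °C
Reagents that add atoms: none
Why: hypervalent-iodine oxidative dearomatisation of a para-alkylphenol; the phenoxy-iodane loses iodobenzene and acetate while the tethered tertiary hydroxyl attacks the para (ipso) carbon in a 5-exo closure to the spiro-oxolane, the carbinol centre reacts through oxygen only, and the spiro centre may form as both epimers because it becomes planar again in step 7.

Step 7
Reactants: 8 spirodienone
Product: 9 δ-tocopherol, (2R)-2,8-dimethyl-2-[(4R,8R)-4,8,12-trimethyltridecyl]-3,4-dihydro-2H-chromen-6-ol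
Conditions: BF3·OEt2 (20 mol%), CH2Cl2, −40 → 0 °C
Reagents that add atoms: none
Why: BF3 binds the carbonyl oxygen of 8 and turns the cross-conjugated dienone into an oxy-substituted cyclohexadienyl cation with positive charge on the two ring carbons that flank the spiro carbon; the spiro carbon then hands its CH2 substituent (C4 of the oxolane) to the unsubstituted neighbour in a suprafacial 1,2-shift (Wagner–Meerwein), the ether oxygen left behind stabilises the new cation as an oxocarbenium ion, and loss of the proton from the carbon that received C4 aromatises the ring and frees the phenol. The closest known reaction type is the dienone–phenol rearrangement of 4-alkyl-4-oxy-cyclohexa-2,5-dienones (p-quinols and their ethers to alkylhydroquinone derivatives, and spirolactones of the same ring system to 6-hydroxy-3,4-dihydrocoumarins). The six-membered pyran ring is closed by this 1,2-carbon shift as a one-atom enlargement of the oxolane, the dienone carbon that receives C4 becoming the sixth ring member, and not by attack of a chain end. No new stereocentre is formed: the spiro centre disappears on aromatisation, so both epimers of 8 should converge on one product, and the quaternary carbinol carbon keeps its R configuration because none of its bonds takes part. The step needs carbon migration in preference to oxygen migration (secured by the oxocarbenium ion that only carbon migration leaves behind), migration to the hydrogen-bearing and not the methyl-bearing neighbour (only the former can lose a proton, whereas a shift to the methyl-bearing carbon builds two adjacent quaternary centres and is reversible), and activation at the carbonyl without ionisation of the tertiary C–O bond (secured by a substoichiometric, carbonyl-selective Lewis acid at low temperature).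

**Compound list**

1 | natural phytol, (2E,7R,11R)-3,7,11,15-tetramethylhexadec-2-en-1-ol | OC/C=C(\C)CCC[C@H](C)CCC[C@H](C)CCCC(C)C | starting material
2 | (2R,3R)-2,3-epoxyphytol | OC[C@H]1O[C@]1(C)CCC[C@H](C)CCC[C@H](C)CCCC(C)C | intermediate
3 | (2S,3R)-2-(iodomethyl)-3-methyl-3-[(4R,8R)-4,8,12-trimethyltridecyl]oxirane | IC[C@H]1O[C@]1(C)CCC[C@H](C)CCC[C@H](C)CCCC(C)C | intermediate
4 | (R)-isophytol, (3R,7R,11R)-3,7,11,15-tetramethylhexadec-1-en-3-ol | O[C@](C=C)(C)CCC[C@H](C)CCC[C@H](C)CCCC(C)C | intermediate
5 | 4-bromo-3-methylphenol | Cc1cc(O)ccc1Br | starting material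
6 | 4-[(1E,3R,7R,11R)-3-hydroxy-3,7,11,15-tetramethylhexadec-1-en-1-yl]-3-methylphenol | O[C@](/C=C/c1ccc(O)cc1C)(C)CCC[C@H](C)CCC[C@H](C)CCCC(C)C | intermediate
7 | 4-[(3R,7R,11R)-3-hydroxy-3,7,11,15-tetramethylhexadecyl]-3-methylphenol | O[C@](CCc1ccc(O)cc1C)(C)CCC[C@H](C)CCC[C@H](C)CCCC(C)C | intermediate
8 | (2R)-2,6-dimethyl-2-[(4R,8R)-4,8,12-trimethyltridecyl]-1-oxaspiro[4.5]deca-6,9-dien-8-one (spiro epimers) | CC1=CC(=O)C=CC12CC[C@@](C)(CCC[C@H](C)CCC[C@H](C)CCCC(C)C)O2 | intermediate
9 | δ-tocopherol, (2R)-2,8-dimethyl-2-[(4R,8R)-4,8,12-trimethyltridecyl]-3,4-dihydro-2H-chromen-6-ol | Cc1cc(O)cc2c1O[C@](C)(CCC[C@H](C)CCC[C@H](C)CCCC(C)C)CC2 | target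

**Step count**

Total steps: 7. Longest linear sequence: 7 steps (1 to 9).

**Steps most likely to fail**

1. Step 7. The 1,2-shift may go to the methyl-bearing ring carbon and be followed by a methyl shift, which would give a ring-methyl positional isomer. The acid may also ionise the tertiary C–O bond, which would scramble the carbinol centre. The fallback gives up the skeletal shift and puts the side chain on the correct ring carbon by cross-coupling; it sets out from 4. 4-Methoxy-2-methylphenol is brominated ortho to the hydroxyl (NBS, MeCN, 0 °C) to 2-bromo-4-methoxy-6-methylphenol F1. Heck coupling of F1 with 4 (Pd(OAc)2, P(o-tol)3, Et3N, DMF, 95 °C) should give 2-[(1E,3R,7R,11R)-3-hydroxy-3,7,11,15-tetramethylhexadec-1-en-1-yl]-4-methoxy-6-methylphenol F2. Hydrogenation (H2, Pd/C, EtOAc) should give 2-[(3R,7R,11R)-3-hydroxy-3,7,11,15-tetramethylhexadecyl]-4-methoxy-6-methylphenol F3. Oxidative demethylation (PhI(OAc)2, MeCN/H2O, 0 °C) should give 2-[(3R,7R,11R)-3-hydroxy-3,7,11,15-tetramethylhexadecyl]-6-methylcyclohexa-2,5-diene-1,4-dione F4. Acid-catalysed ketalisation of F4 in methanol (HC(OMe)3, cat. H2SO4) to (2R)-8a-methoxy-2,8-dimethyl-2-[(4R,8R)-4,8,12-trimethyltridecyl]-3,4-dihydro-2H-chromen-6(8aH)-one F5 (not isolated), followed by reduction with ascorbic acid, is the sequence known for α-tocopherylquinone. It closes the pyran ring with the carbinol C–O bond intact and comes back to the route at 9.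

2. Step 6. Intermolecular coupling of the oxidised phenol, or its tautomerisation to a quinone methide through the benzylic hydrogens, may outrun capture at the ipso carbon by the hindered tertiary hydroxyl next to the ortho methyl group. The fallback changes the species that is oxidised; it sets out from 7. O-Methylation (MeI, K2CO3, acetone) should give (3R,7R,11R)-1-(4-methoxy-2-methylphenyl)-3,7,11,15-tetramethylhexadecan-3-ol F6. PhI(OCOCF3)2 in (CF3)2CHOH/H2O at 0 °C oxidises this aryl ether by single-electron transfer to its radical cation, the hydroxyl adds at the ring carbon para to methoxy, and water removes the O-methyl oxocarbenium ion as methanol. This comes back to the route at 8.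

3. Step 4. Oxidative addition into the electron-rich, ortho-substituted bromophenol may be slow, and the tertiary allylic alcohol may dehydrate at the Heck temperature. The fallback makes the same C–C bond as an sp3–sp2 coupling; it sets out from 4. Hydroboration of the vinyl group with 9-BBN (THF, 0 → 25 °C) should give (3S,7R,11R)-1-(9-borabicyclo[3.3.1]nonan-9-yl)-3,7,11,15-tetramethylhexadecan-3-ol F7 (not isolated; same spatial arrangement, the descriptor changes by CIP priority only). B-alkyl Suzuki–Miyaura coupling of F7 with 5 (Pd(dppf)Cl2, aq. K3PO4, THF/DMF, 60 °C) should give the saturated phenol directly and comes back to the route at 7, which also removes step 5.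

**Further compounds**

F1 | step 7 | 2-bromo-4-methoxy-6-methylphenol | COc1cc(C)c(O)c(Br)c1
F2 | step 7 | 2-[(1E,3R,7R,11R)-3-hydroxy-3,7,11,15-tetramethylhexadec-1-en-1-yl]-4-methoxy-6-methylphenol | O[C@](/C=C/c1cc(OC)cc(C)c1O)(C)CCC[C@H](C)CCC[C@H](C)CCCC(C)C
F3 | step 7 | 2-[(3R,7R,11R)-3-hydroxy-3,7,11,15-tetramethylhexadecyl]-4-methoxy-6-methylphenol | O[C@](CCc1cc(OC)cc(C)c1O)(C)CCC[C@H](C)CCC[C@H](C)CCCC(C)C
F4 | step 7 | 2-[(3R,7R,11R)-3-hydroxy-3,7,11,15-tetramethylhexadecyl]-6-methylcyclohexa-2,5-diene-1,4-dione | O[C@](CCC1=CC(=O)C=C(C)C1=O)(C)CCC[C@H](C)CCC[C@H](C)CCCC(C)C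
F5 | step 7 | (2R)-8a-methoxy-2,8-dimethyl-2-[(4R,8R)-4,8,12-trimethyltridecyl]-3,4-dihydro-2H-chromen-6(8aH)-one (C8a epimers) | CC1=CC(=O)C=C2CC[C@@](C)(CCC[C@H](C)CCC[C@H](C)CCCC(C)C)OC12OC
F6 | step 6 | (3R,7R,11R)-1-(4-methoxy-2-methylphenyl)-3,7,11,15-tetramethylhexadecan-3-ol | O[C@](CCc1ccc(OC)cc1C)(C)CCC[C@H](C)CCC[C@H](C)CCCC(C)C
F7 | step 4 | (3S,7R,11R)-1-(9-borabicyclo[3.3.1]nonan-9-yl)-3,7,11,15-tetramethylhexadecan-3-ol | O[C@](CCB1C2CCCC1CCC2)(C)CCC[C@H](C)CCC[C@H](C)CCCC(C)C
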